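**Retrosynthetic overview**

- The C6 chloride comes from a 6R allylic alcohol by SN2 chlorination; that alcohol comes from a Ni/Cr closure of the C5–C6 bond (vinyl bromide onto aldehyde), which forms the ten-membered ring last.
- Ring A comes from an α-ketol ring expansion of a 1-acetylcyclopent-2-en-1-ol: C10 shifts from C12 to the acetyl carbon, turning the five-membered ring into the 6-hydroxy-6-methylcyclohexenone and setting C11.
- The C2 carbinol comes from a ketone (CBS) unmasked from a vinylsilane; the butanolide (C7, C8) comes from OH-directed epoxidation of a C7=C8 alkene followed by epoxide-opening lactonization.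
- C1, C10 and C9 come from a one-pot Cu-catalysed asymmetric conjugate addition of a silyl-dienylalane to 3-methylcyclopentenone with aldol capture by an enal.
- Ring order: cyclopentenone (purchased) → γ-lactone → ring A by expansion → ten-membered ring.

Assumptions: briarane numbering (C1–C20) is used in all names, and β means the face of ring A that carries the C1 methyl. Compounds 16–22 are ~1:1 C17 epimer mixtures (4, 6 and 8 are racemic), so C17 is left unspecified in their SMILES until it is fixed in step 10. CIP descriptors were derived by hand from the SMILES; the SMILES are authoritative.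

**Step 1**
Reactants: 1 ethyl propanoate; 2 allyl bromide
Product: 4 ethyl 2-methylpent-4-enoate (racemic), via lithium enolate 3 (not isolated)
Conditions: LDA, THF, −78 °C; then 2, −78 °C to rt
Reagents that add atoms: none
Why: Kinetic ester-enolate alkylation with a reactive allylic bromide gives the α-allyl ester; no stereocontrol is needed because this centre (C17) is equilibrated in step 10.

**Step 2**
Reactants: 4 ethyl 2-methylpent-4-enoate
Product: 6 ethyl 2-methyl-4-oxobutanoate (racemic), via ozonide 5 (not isolated)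
Conditions: O3, CH2Cl2, −78 °C; then Me2S, −78 °C to rt
Reagents that add atoms: ozone, [O-][O+]=O
Why: Ozonolysis with reductive work-up cleaves the terminal alkene to the aldehyde and leaves the ester untouched.

**Step 3**
Reactants: 6 ethyl 2-methyl-4-oxobutanoate; 7 2,2-dimethoxyacetaldehyde
Product: 8 ethyl (3E)-3-formyl-5,5-dimethoxy-2-methylpent-3-enoate (racemic)
Conditions: pyrrolidine (20 mol%), PhCO2H (20 mol%), 7 (1.5 equiv), CH2Cl2, rt
Reagents that add atoms: none
Why: Amine-catalysed cross-aldol condensation (enamine of 6 adds to the poorly enolisable, highly electrophilic aldehyde 7, then E1cB dehydration) gives the thermodynamically preferred (E)-2-substituted enal.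

**Step 4**
Reactants: 9 ethynyltrimethylsilane; 10 2,3-dibromoprop-1-ene
Product: 12 (4-bromopent-4-en-1-yn-1-yl)trimethylsilane, via alkynyl Grignard 11 (not isolated)
Conditions: EtMgBr, THF, 0 °C to rt; then CuBr (5 mol%), 10, 50 °C
Reagents that add atoms: none
Why: Copper-catalysed coupling of an alkynyl Grignard reagent with the allylic bromide (SN2 and SN2′ give the same product) forms the skipped enyne, the vinylic C–Br bond being inert.

**Step 5**
Reactants: 12 (4-bromopent-4-en-1-yn-1-yl)trimethylsilane; 13 3-methylcyclopent-2-en-1-one; 8 ethyl (3E)-3-formyl-5,5-dimethoxy-2-methylpent-3-enoate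
Product: 16 aldol adduct (1S,9R,10S; cyclopentan-12-one with 1β-Me, 1α-silyldienyl, 10β-CH(OH) side chain; 7E; C17 epimers), via alkenylalane 14 (not isolated), via aluminium enolate 15 (not isolated)
Conditions: 12, DIBAL-H, hexane/THF, 55 °C; then 13, chiral sulfonate-NHC·Ag (2.5 mol%), Cu(OTf)2 (5 mol%), THF, −30 °C; then 8, −78 °C; aq. Rochelle salt
Reagents that add atoms: none
Why: Syn-hydroalumination of the silylalkyne puts Al on the Si-bearing carbon, NHC–Cu-catalysed asymmetric conjugate addition of the alkenylalane to the β-methyl enone sets the C1 quaternary centre under catalyst control, and the regiodefined aluminium (E)-enolate adds to the enal through a Zimmerman–Traxler chair anti to the bulky silyldienyl group, which sets C10 (C9 cis to the C1 methyl) and C9 (anti aldol).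

**Step 6**
Reactants: 16 aldol adduct
Product: 18 hydroxy-lactone (7,19-olide; free 8-OH and 9-OH; 1S,7R,8R,9R,10S), via epoxy alcohol 17 (not isolated)
Conditions: VO(acac)2 (5 mol%), t-BuOOH, CH2Cl2, 0 °C; then Ti(OiPr)4 (20 mol%), rt; aq. tartaric acid
Reagents that add atoms: tert-butyl hydroperoxide, CC(C)(C)OO
Why: Hydroxyl-directed vanadium epoxidation of the 2-substituted allylic alcohol is erythro-selective (A1,2 strain) and fixes C8, and Ti-assisted 5-exo opening of the 2,3-epoxy alcohol at C7 by the ester carbonyl with inversion sets C7 and forms the γ-lactone with loss of ethanol.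

**Step 7**
Reactants: 18 hydroxy-lactone
Product: 19 8,9-O-isopropylidene acetal of 18
Conditions: 2-methoxypropene, PPTS (cat.), CH2Cl2, 0 °C
Reagents that add atoms: 2-methoxypropene, C=C(C)OC
Why: Kinetic acetonide formation ties up the 8,9-diol, which blocks retro-aldol, oxidation of 9-OH and trans-lactonisation in the next three steps.

**Step 8**
Reactants: 19 acetonide
Product: 20 cyclopent-13-en-12-one (A-nor enone)
Conditions: IBX (2 equiv), DMSO/PhF, 70 °C
Reagents that add atoms: none
Why: IBX dehydrogenation of the ketone can only give the C13=C14 enone because C1 is quaternary.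

**Step 9**
Reactants: 20 A-nor enone
Product: 22 A-nor α-ketol (12α-acetyl-12β-hydroxy-cyclopent-13-ene), via enol-ether carbinol 21 (not isolated)
Conditions: CH2=C(OEt)Li (from ethyl vinyl ether, t-BuLi), CeCl3, THF, −78 °C; then 0.1 M HCl, THF, 0 °C
Reagents that add atoms: 1-ethoxyvinyllithium, [Li]C(=C)OCC; water, O
Why: Cerium-mediated 1,2-addition of the acetyl-anion equivalent to the enone carbonyl, anti to the bulky C10 substituent, sets C12, and mild hydrolysis of the enol ether unveils the tertiary α-ketol without touching lactone, acetonide or acetal.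

**Step 10**
Reactants: 22 A-nor α-ketol
Product: 23 ring-expanded hydroxy-enone (11α-hydroxy-11β-methyl-cyclohex-13-en-12-one; 1S,7R,8R,9R,10S,11S,17R)
Conditions: t-BuOK (0.3 equiv), t-BuOH/THF (1:4), 0 °C to rt
Reagents that add atoms: none
Why: Proposed new method: base-promoted α-ketol ring expansion of a 1-acetylcyclopent-2-en-1-ol, a substrate class (allylic tertiary α-ketol in which the sp3 ring carbon must migrate in preference to the vinyl carbon) on which this rearrangement has not been shown; the C12 alkoxide triggers a 1,2-shift of C10 (with retention) onto the acetyl carbonyl carbon through the transoid, non-chelated O–C–C=O arrangement, which places the new 11-methyl cis to C9 (11S), the reaction is driven by five-to-six ring enlargement and by the gain of enone conjugation so that the reversible vinyl-shift pathway drains back, and the same alkoxide equilibrates C17 to the more stable epimer (methyl anti to the C9 branch); the closest known reaction is the D-homoannulation of 17-hydroxy-20-keto steroids and of saturated 1-acylcycloalkanols.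

**Step 11**
Reactants: 23 ring-expanded hydroxy-enone
Product: 25 2,12-dione (C2 ketone; free 8-, 9-, 11-OH; C6 dimethyl acetal; 2-bromoallyl terminus), via epoxysilane 24 (not isolated)
Conditions: m-CPBA, NaHCO3, CH2Cl2, 0 °C; then CSA (cat.), MeOH, rt; aq. NaHCO3
Reagents that add atoms: m-chloroperbenzoic acid, OOC(=O)c1cccc(Cl)c1
Why: Prilezhaev epoxidation is selective for the electron-rich vinylsilane (bromoalkene and enone are deactivated), acid opens the epoxysilane through the β-silyl cation with loss of silicon to give the C2 ketone (epoxysilane-to-ketone unmasking), and acidic methanol also removes the acetonide while the dimethyl acetal is retained.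

**Step 12**
Reactants: 25 2,12-dione
Product: 26 (2R)-2-hydroxy compound (free 2-, 8-, 9-, 11-OH)
Conditions: (S)-Me-CBS (0.5 equiv), catecholborane, toluene, −78 °C
Reagents that add atoms: none
Why: Corey–Bakshi–Shibata reduction delivers hydride to the tert-alkyl/n-alkyl ketone to give the 2R carbinol, matched with Felkin–Anh control from C1, while the conjugated C12 ketone flanked by the fully substituted C11 reacts far more slowly.

**Step 13**
Reactants: 26 (2R)-2-hydroxy compound
Product: 27 2,9-diacetate
Conditions: Ac2O, pyridine, DMAP (cat.), CH2Cl2, 0 °C to rt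
Reagents that add atoms: acetic anhydride, CC(=O)OC(C)=O
Why: DMAP-catalysed acylation esterifies the two secondary hydroxyls, whereas the tertiary 8- and 11-hydroxyls are too hindered to react.

**Step 14**
Reactants: 27 2,9-diacetate
Product: 28 C6 aldehyde
Conditions: TFA/H2O (9:1), CH2Cl2, 0 °C
Reagents that add atoms: water, O
Why: Acid-catalysed hydrolysis of the deactivated α-acyloxy dimethyl acetal liberates the aldehyde under conditions that acetates, lactone and tertiary alcohols tolerate.

**Step 15**
Reactants: 28 C6 aldehyde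
Product: 29 (6R)-allylic alcohol macrocycle (5(16)-ene, 6-OH)
Conditions: CrCl2 (6 equiv), NiCl2 (5 mol%), Kishi chiral sulfonamide ligand (enantiomer giving 6R), Et3N, THF, rt, 2 mM
Reagents that add atoms: none
Why: Nozaki–Hiyama–Kishi reaction: Ni inserts into the vinyl bromide, transmetalation gives the alkenylchromium(III), which adds chemoselectively to the aldehyde at high dilution to close the ten-membered ring and create the exocyclic methylene, the chiral sulfonamide–chromium complex controlling the C6 carbinol.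

**Step 16**
Reactants: 29 (6R)-allylic alcohol macrocycle
Product: 30 target CNP0261648.1 (1S,2R,6S,7R,8R,9R,10S,11S,17R)
Conditions: PPh3, Cl3CCN, CH2Cl2, 0 °C
Reagents that add atoms: trichloroacetonitrile, ClC(Cl)(Cl)C#N
Why: Appel-type chlorination displaces the alkoxyphosphonium by chloride in an SN2 reaction with inversion to give the 6S chloride, the adjacent electron-withdrawing lactone oxygen disfavouring ionisation and SN2′ and the tertiary alcohols being unreactive.

**Compound list**

1 | ethyl propanoate | CCC(=O)OCC | starting material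
2 | allyl bromide | C=CCBr | starting material
3 | lithium enolate of ethyl propanoate | CC=C(OCC)O[Li] | intermediate (not isolated)
4 | ethyl 2-methylpent-4-enoate (racemic) | C=CCC(C)C(=O)OCC | intermediate
5 | ozonide of 4 (ethyl 2-methyl-3-(1,2,4-trioxolan-3-yl)propanoate) | CCOC(=O)C(C)CC1OCOO1 | intermediate (not isolated)
6 | ethyl 2-methyl-4-oxobutanoate (racemic) | CCOC(=O)C(C)CC=O | intermediate
7 | 2,2-dimethoxyacetaldehyde | COC(OC)C=O | starting material
8 | ethyl (3E)-3-formyl-5,5-dimethoxy-2-methylpent-3-enoate (racemic; carbons = C19, C17, C18, C8, C9, C7, C6) | CCOC(=O)C(C)/C(C=O)=C\C(OC)OC | intermediate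
9 | ethynyltrimethylsilane | C[Si](C)(C)C#C | starting material
10 | 2,3-dibromoprop-1-ene | C=C(Br)CBr | starting material
11 | [(trimethylsilyl)ethynyl]magnesium bromide | C[Si](C)(C)C#C[Mg]Br | intermediate (not isolated)
12 | (4-bromopent-4-en-1-yn-1-yl)trimethylsilane | C[Si](C)(C)C#CCC(Br)=C | intermediate
13 | 3-methylcyclopent-2-en-1-one | CC1=CC(=O)CC1 | starting material
14 | [(1Z)-4-bromo-1-(trimethylsilyl)penta-1,4-dien-1-yl]diisobutylalane | C=C(Br)C/C=C(\[Si](C)(C)C)[Al](CC(C)C)CC(C)C | intermediate (not isolated)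
15 | diisobutylaluminium enolate of (S)-3-methyl-3-[(1Z)-4-bromo-1-(trimethylsilyl)penta-1,4-dienyl]cyclopentanone (enolate C12=C10) | C=C(Br)C/C=C(\[Si](C)(C)C)[C@@]1(C)CCC(O[Al](CC(C)C)CC(C)C)=C1 | intermediate (not isolated)
16 | aldol adduct (1S,9R,10S): cyclopentan-12-one with 1β-Me, 1α-[(Z)-silyldienyl], 10β-[C9H(OH)–C8(=C7H–C6H(OMe)2)–C17H(Me)CO2Et], 7E, 9,10-anti; C17 epimers | C=C(Br)C/C=C(\[Si](C)(C)C)[C@@]1(C)CCC(=O)[C@@H]1[C@@H](O)/C(=C/C(OC)OC)C(C)C(=O)OCC | intermediate
17 | 7,8-epoxide of 16 (erythro epoxy alcohol, trans-epoxide; C17 epimers) | C=C(Br)C/C=C(\[Si](C)(C)C)[C@@]1(C)CCC(=O)[C@@H]1[C@@H](O)[C@]2(O[C@@H]2C(OC)OC)C(C)C(=O)OCC | intermediate (not isolated)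
18 | hydroxy-lactone (1S,7R,8R,9R,10S): 7,19-olide with free 8-OH and 9-OH, C6 dimethyl acetal; C17 epimers | C=C(Br)C/C=C(\[Si](C)(C)C)[C@@]1(C)CCC(=O)[C@@H]1[C@@H](O)[C@]1(O)C(C)C(=O)O[C@H]1C(OC)OC | intermediate
19 | 8,9-O-isopropylidene acetal of 18 | C=C(Br)C/C=C(\[Si](C)(C)C)[C@@]1(C)CCC(=O)[C@@H]1[C@H]2OC(C)(C)O[C@]23C(C)C(=O)O[C@H]3C(OC)OC | intermediate
20 | A-nor enone (cyclopent-13-en-12-one; 8,9-acetonide) | C=C(Br)C/C=C(\[Si](C)(C)C)[C@@]1(C)C=CC(=O)[C@@H]1[C@H]2OC(C)(C)O[C@]23C(C)C(=O)O[C@H]3C(OC)OC | intermediate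
21 | 12α-(1-ethoxyvinyl)-12β-hydroxy adduct of 20 | C=C(Br)C/C=C(\[Si](C)(C)C)[C@@]1(C)C=C[C@@](O)(C(=C)OCC)[C@@H]1[C@H]2OC(C)(C)O[C@]23C(C)C(=O)O[C@H]3C(OC)OC | intermediate (not isolated)
22 | A-nor α-ketol: 12α-acetyl-12β-hydroxy-cyclopent-13-ene (acetyl = C11, C20) | C=C(Br)C/C=C(\[Si](C)(C)C)[C@@]1(C)C=C[C@@](O)(C(C)=O)[C@@H]1[C@H]2OC(C)(C)O[C@]23C(C)C(=O)O[C@H]3C(OC)OC | intermediate
23 | ring-expanded hydroxy-enone (1S,7R,8R,9R,10S,11S,17R): 11α-OH, 11β-Me, 12-oxo, 13-ene; 8,9-acetonide | C=C(Br)C/C=C(\[Si](C)(C)C)[C@@]1(C)C=CC(=O)[C@@](C)(O)[C@@H]1[C@H]2OC(C)(C)O[C@]23[C@@H](C)C(=O)O[C@H]3C(OC)OC | intermediate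
24 | 2,3-epoxysilane of 23 (epoxide diastereomers, inconsequential) | C=C(Br)CC1OC1([Si](C)(C)C)[C@@]2(C)C=CC(=O)[C@@](C)(O)[C@@H]2[C@H]3OC(C)(C)O[C@]34[C@@H](C)C(=O)O[C@H]4C(OC)OC | intermediate (not isolated)
25 | 2,12-dione with free 8-, 9-, 11-OH, C6 dimethyl acetal, 2-bromoallyl terminus | C=C(Br)CCC(=O)[C@@]1(C)C=CC(=O)[C@@](C)(O)[C@@H]1[C@@H](O)[C@]1(O)[C@@H](C)C(=O)O[C@H]1C(OC)OC | intermediate
26 | (2R)-2-hydroxy compound (2,8,9,11-tetraol) | C=C(Br)CC[C@@H](O)[C@@]1(C)C=CC(=O)[C@@](C)(O)[C@@H]1[C@@H](O)[C@]1(O)[C@@H](C)C(=O)O[C@H]1C(OC)OC | intermediate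
27 | 2,9-diacetate | C=C(Br)CC[C@@H](OC(C)=O)[C@@]1(C)C=CC(=O)[C@@](C)(O)[C@@H]1[C@@H](OC(C)=O)[C@]1(O)[C@@H](C)C(=O)O[C@H]1C(OC)OC | intermediate
28 | C6 aldehyde (5,6-seco precursor with 2-bromoallyl terminus) | C=C(Br)CC[C@@H](OC(C)=O)[C@@]1(C)C=CC(=O)[C@@](C)(O)[C@@H]1[C@@H](OC(C)=O)[C@]1(O)[C@@H](C)C(=O)O[C@H]1C=O | intermediate
29 | (6R)-allylic alcohol macrocycle (target with 6-OH of opposite configuration in place of Cl) | C=C1CC[C@@H](OC(C)=O)[C@@]2(C)C=CC(=O)[C@@](C)(O)[C@@H]2[C@@H](OC(C)=O)[C@]2(O)[C@@H](C)C(=O)O[C@H]2[C@@H]1O | intermediate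
30 | CNP0261648.1 (1S,2R,6S,7R,8R,9R,10S,11S,17R) | C=C1CC[C@@H](OC(C)=O)[C@@]2(C)C=CC(=O)[C@@](C)(O)[C@@H]2[C@@H](OC(C)=O)[C@]2(O)[C@@H](C)C(=O)O[C@H]2[C@H]1Cl | target

**Step count and risks**

Total steps: 16. Longest linear sequence: 15 (steps 1–3, then 5–16).

Steps most likely to fail:

Step 10 (the new α-ketol ring expansion on an allylic ketol; risks are vinyl migration, erosion of C11 by reversibility, and incomplete C17 equilibration). The fallback uses only known chemistry, sets out from 19 and comes back at 23. The saturated ketone 19 is treated with 1-ethoxyvinyllithium/CeCl3 to give the saturated enol-ether carbinol F1, which is hydrolysed with dilute HCl to the saturated 1-acetylcyclopentanol F2. This undergoes the established base-mediated α-ketol ring expansion of 1-acylcyclopentanols (t-BuOK, t-BuOH/THF, which also equilibrates C17) to the saturated 11-hydroxy-12-ketone F3. IBX dehydrogenation, possible only towards C13–C14, then gives 23. If the 12-epimer of 22 forms instead, a chelating Lewis acid (Al(Ot-Bu)3) should lead to the same 11S product through the cisoid arrangement.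

Step 5 (three-component conjugate addition/aldol with a trisubstituted silyl-alkenylalane and capture next to a new quaternary centre). The fallback sets out from 14 and 13 and comes back at 16. The conjugate addition is run alone and quenched with TMSOTf to give the isolable trimethylsilyl enol ether F4. This is cleaved with MeLi in THF to the lithium enolate F5, which is added to enal 8 at −78 °C (closed transition state, same anti sense) to give 16.

Step 15 (ten-membered ring closure and C6 configuration). The fallback sets out from 28 and comes back at 29. Pinnick oxidation of 28 gives the carboxylic acid F6, which is converted with 2,2′-dipyridyl disulfide/PPh3 into the 2-pyridyl thioester F7. Ni/Zr-mediated intramolecular ketone synthesis (NiBr2(dtbbpy), Cp2ZrCl2, Zn, DMI, high dilution) closes the ring at the acyl oxidation level to the macrocyclic α-methylene ketone F8. Reagent-controlled CBS reduction then gives 29.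

**Further compounds**

F1 | step 10 | saturated 12α-(1-ethoxyvinyl)-12β-hydroxy adduct of 19 | C=C(Br)C/C=C(\[Si](C)(C)C)[C@@]1(C)CC[C@@](O)(C(=C)OCC)[C@@H]1[C@H]2OC(C)(C)O[C@]23C(C)C(=O)O[C@H]3C(OC)OC
F2 | step 10 | saturated A-nor α-ketol (12α-acetyl-12β-hydroxycyclopentane) | C=C(Br)C/C=C(\[Si](C)(C)C)[C@@]1(C)CC[C@@](O)(C(C)=O)[C@@H]1[C@H]2OC(C)(C)O[C@]23C(C)C(=O)O[C@H]3C(OC)OC
F3 | step 10 | saturated ring-expanded 11α-hydroxy-11β-methylcyclohexan-12-one | C=C(Br)C/C=C(\[Si](C)(C)C)[C@@]1(C)CCC(=O)[C@@](C)(O)[C@@H]1[C@H]2OC(C)(C)O[C@]23[C@@H](C)C(=O)O[C@H]3C(OC)OC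
F4 | step 5 | trimethylsilyl enol ether of (S)-3-methyl-3-[(1Z)-4-bromo-1-(trimethylsilyl)penta-1,4-dienyl]cyclopentanone | C=C(Br)C/C=C(\[Si](C)(C)C)[C@@]1(C)CCC(O[Si](C)(C)C)=C1
F5 | step 5 | lithium enolate corresponding to F4 | C=C(Br)C/C=C(\[Si](C)(C)C)[C@@]1(C)CCC(O[Li])=C1
F6 | step 15 | C6 carboxylic acid from 28 | C=C(Br)CC[C@@H](OC(C)=O)[C@@]1(C)C=CC(=O)[C@@](C)(O)[C@@H]1[C@@H](OC(C)=O)[C@]1(O)[C@@H](C)C(=O)O[C@H]1C(=O)O
F7 | step 15 | C6 S-(2-pyridyl) thioester | C=C(Br)CC[C@@H](OC(C)=O)[C@@]1(C)C=CC(=O)[C@@](C)(O)[C@@H]1[C@@H](OC(C)=O)[C@]1(O)[C@@H](C)C(=O)O[C@H]1C(=O)Sc1ccccn1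
F8 | step 15 | macrocyclic 6-ketone (5(16)-en-6-one) | C=C1CC[C@@H](OC(C)=O)[C@@]2(C)C=CC(=O)[C@@](C)(O)[C@@H]2[C@@H](OC(C)=O)[C@]2(O)[C@@H](C)C(=O)O[C@H]2C1=O
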